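If the maple curve flattens with Xp at a quarter of the Xa charged, I take that as a second way out for Xa, and I reckon the flask with two times.

| flask | Xa | Xb | Xc | time |
|---|---|---|---|---|
| maple | 0.600 M | 1.80 M | 0.0300 M |  |
| larch | 0.360 M | 1.56 M | 0.0300 M |  |
| ash | 0.600 M | 0.900 M | 0.0300 M |  |
| elm | 1.80 M | 1.80 M | 0.0300 M |  |
| cedar | 0.600 M | 1.80 M | 0.0300 M | 210 min |

| maple run: time / min | maple run: [Xp] / M | larch run: time / min | larch run: [Xp] / M | ash run: time / min | ash run: [Xp] / M | elm run: time / min | elm run: [Xp] / M |
|---|---|---|---|---|---|---|---|
| 1.4 | 0.015 | 1.4 | 0 | 1.4 | 0.003 | 1.4 | 0.039 |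
| 3.1 | 0.034 | 3.1 | 0.024 | 3.1 | 0.024 | 3.1 | 0.084 |
| 7.0 | 0.071 | 7.0 | 0.041 | 7.0 | 0.039 | 7.0 | 0.168 |
| 16 | 0.116 | 16 | 0.061 | 16 | 0.066 | 16 | 0.292 |
| 35 | 0.145 | 35 | 0.080 | 35 | 0.079 | 35 | 0.400 |

(standard deviation of a reading: 0.005 M)

- Overall: Xa + Xb -> Xp, with Xc as catalyst.
- Constant volume, constant temperature.
- A reading of a species includes what of it is bound.
- An order is taken over about fifteen percent of the charge, up and down.

1. the power of [Xb] that the first rate follows, about the charge of the maple run; measure it at two percent of Xa made into Xp
2. the power of [Xa] that the first rate follows, about the charge of the maple run; measure it at two percent of Xa made into Xp (one fixed amount of Xp, the same in the runs compared)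
3. Xp in the cedar run at 210 min, as a share of the Xa charged

I started with maple. Taking the last reading as near the end, the gap below it shrank from 0.0740 M at 7.0 min to 0.0290 M at 16 min, so the curve closed with a time of 9.61 min. Adding the rise still due after 35 min put the end at 0.150 M, a share of 24.9%.

Suppose Xa leaves by two first-order exits, the product one being pseudo-first-order with Xb in excess. Their rates then add up to the closing rate and split in that share. This gave a product time of 38.5 min and a loss time of 12.8 min. Their ratio, 3.01, counts the Xa lost for each Xa that becomes Xp. I call it the exit ratio, product time over loss time, at the charge of maple; its inverse is the selectivity factor toward Xp at that charge.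

Cedar has the charge of maple, and 210 min is 21.9 closing times, so I committed to the same share, 24.9%.

I tried the ratio on ash, with half the Xb of maple. Stretching the product time by that factor gave an end of 0.0855 M, and the ash reading at 35 min was lower, at 0.079 M, by 1.30 standard deviations.

The forecast gave 0.95 for Xb, 0.85 for Xa and 26% for cedar, a point above my share and on other grounds: “Cedar should sit at equilibrium”.

The flask gave 1.1, 0.82 and 25.0%.

    2 Xc ⇌ Xc2, settled at all times (65.40 M⁻¹)
    Xc + Xa + Xb → Xp + Xc (1.554 M⁻² min⁻¹)
    2 Xa ⇌ Xa2, settled at all times (0.6230 M⁻¹)
    Xa → E (0.09480 min⁻¹)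

The loss exit is the conversion of Xa into E, and the cedar run without that step proves it. At an exit ratio of 3.01, my reckoning sent 75.1% of the Xa charged in cedar through that exit. With the conversion of Xa into E taken away, the cedar run reached 98.9%, against 25.0% with the conversion of Xa into E in place.

(The earlier runs and the new flask are simulated with made-up constants.)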